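**Time first.** With time the target in this flask stops climbing. The delta run, which is this very flask so far, reads 42% at 1.33 h and then lies flat, averaging 56.0% from 4.00 h on. The theta run, at 31 °C with 0.15 mol% of free catalyst, lies flat at 52.0% from 2.00 h on.

| flask | substrate | partner | free catalyst | temperature | remark | time |
|---|---|---|---|---|---|---|
| delta | 0.80 M | 3 equiv | 0.1 mol% | 25 °C | the very flask that is asked about, followed so far |  |
| theta | 0.80 M | 3 equiv | 0.15 mol% | 31 °C | run made earlier |  |
| flask | 0.80 M | 3.00 equiv | 0.1 mol% | 25 °C |  | 8.0 h |

| run | time / h | target / % |
|---|---|---|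
| delta | 1.33 | 42 |
| delta | 2.50 | 52 |
| delta | 4.00 | 56 |
| delta | 5.00 | 55 |
| delta | 6.00 | 58 |
| delta | 8.00 | 55 |
| theta | 0.250 | 24 |
| theta | 0.833 | 39 |
| theta | 1.33 | 50 |
| theta | 2.00 | 52 |
| theta | 3.00 | 51 |
| theta | 4.00 | 53 |

(scatter of a reading: 1.5 percentage points)

- Friday's: change nothing and wait 2.5 h more
- Wednesday's: at 8.0 h raise the temperature by 20 K, then wait 2.5 h
- Thursday's: at 8.0 h add free catalyst, 100% of the amount charged, then wait 2.5 h
- Monday's: at 8.0 h take out 90% of the target then present, then wait 2.5 h

- target taken out counts as made
- additions bring no volume worth counting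

- target, in percent of the substrate first charged, at 8.0 h
- which option adds most target ("none" when 2 percentage points or less is all one gets) (Friday's / Wednesday's / Thursday's / Monday's / none)
- target present, with what was taken out counted in, in percent of the substrate first charged, after Wednesday's
- target present, with what was taken out counted in, in percent of the substrate first charged, after Monday's

**End state.** A flat line has two readings: a balance between substrate and target, or a reaction that has stopped with substrate unused. A balance refills when target is taken out; a stop does not. These runs cannot separate the two, so it is my judgement that I commit to a stop, with partner as what is lost.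

**Stall exponent.** I take the fraction of substrate lost per hour as proportional to free catalyst and as dying away while partner is lost, so it is no constant. The logarithm of charged over left therefore adds up that falling fraction over time. For this flask it ends at 0.821, which I call the stall exponent S, the logarithm of substrate charged over substrate left on the flat line. Theta, scaled to this flask's loading, gives 0.489, less, so that warming step multiplies S by 0.596.

**My reckoning.** The first delta reading gives an approach constant of 1.04 h⁻¹, a half-time of 0.665 h, and 8.0 h is far longer. I therefore take 56.0% as the answer now. With S stopped, I expect that same figure after Wednesday's and after Monday's, and "none" as best.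

**The forecast.** It differs from me, holding that “The simplest reading is an exothermic equilibrium”. It gives 56% now (54.5% to 57.5%) and Monday's as best, with 43% after Wednesday's (36% to 49%) and 75% after Monday's (69% to 80%).

**The result.** The flask gives 55.6%, 55.6% after Wednesday's and 55.7% after Monday's, and the best choice is none. Monday's adds 0.16 percentage points, the most of the options, yet less than the margin.

    substrate + free catalyst ⇌ catalyst intermediate A (K = 0.930 M⁻¹, k = 5.61 M⁻¹ s⁻¹, Ea = 56.0 kJ mol⁻¹, ΔH = −31.0 kJ mol⁻¹)
    partner + catalyst intermediate A ⇌ catalyst intermediate B (K = 0.123 M⁻¹, k = 0.261 M⁻¹ s⁻¹, Ea = 53.0 kJ mol⁻¹, ΔH = −90.0 kJ mol⁻¹)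
    partner → decomposed reagent (k = 1.80 × 10⁻⁴ s⁻¹, Ea = 89.0 kJ mol⁻¹)
    catalyst intermediate C ⇌ free catalyst + target (K = 0.400 M, k = 0.822 s⁻¹, Ea = 78.0 kJ mol⁻¹, ΔH = −17.0 kJ mol⁻¹)
    catalyst intermediate B → catalyst intermediate C (k = 29.8 s⁻¹, Ea = 63.0 kJ mol⁻¹)
    (constants at 25 °C)

**Warmer neighbour.** At 8.00 h the flask holds partner at 0.231% of its charge beside 1.95 M of decomposed reagent. Left ten times as long, to 80.0 h, the flask reads 55.7%, so S stays near 0.821. A repeat at 40 °C stands 2.50 warming steps up, which carries S to 0.225 and the target to 20.2%. The simulated repeat gives 23.8%, with partner at 0% of its charge.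

The earlier runs and the new flask were generated by integration with made-up constants.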